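**Plan**

1. The last disconnection cuts the ring-fusion bond C8a–C4a and the pyran bond O2–C3 together. Behind it lie O7–C4a and C5–C6 (a temporary furanone), then C4a–C4 (allenyllithium plus amide), C7–C8 (enolate acylation), C8a–C1 (amide acetal) and C4–C(alkyne).
2. Enabling feature: in the target the C7 oxygen (O7) and C4a are 1,3-related across C6, and C4a is the β-carbon of the C6 enone. They can therefore be tied as a 3(2H)-furanone (ring O7–C7–C6–C5–C4a) whose C4a is an electrophilic vinylogous-ester carbon lying over C8a of the β-ketoaldehyde arm on C7.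
3. O5 and O7 are also 1,3-related, so the butanoyl group is parked on O5 and passes to O7 when the furanone opens. The allene C4=C3=C stores the oxidation level of C3.
4. Forward: lactate-derived dioxolanone (temporary, carries the stereocentre), then the furanone (temporary), then in one step the carbocycle (C5–C6–C7–C8–C8a–C4a) and the pyran (O2–C1–C8a–C4a–C4–C3) while the furanone opens; one silyl ether is removed last.
5. Stereochemistry: the only stereocentre, C7 (R), comes from (S)-lactic acid. The cis-2-tert-butyl dioxolanone enolate is acylated anti to tert-butyl with retention, and C7 is quaternary from then on.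

Key step: step 7

Remark: atoms carry the 6H-isochromene numbering of the target (C1, O2, C3, C4, C4a, C5, C6, C7, C8, C8a; O5 and O7 are the oxygens on C5 and C7). Compounds 7 to 14 are racemic at the allene axis, and 9 and 13 are also epimeric at C5 and C8a respectively; all these epimers converge in step 7.

Step 1
Reactants: 1 (2S,5S)-2-tert-butyl-5-methyl-1,3-dioxolan-4-one
Product: 2 (2S,5R)-5-acetyl-2-tert-butyl-5-methyl-1,3-dioxolan-4-one
Conditions: LiN(iPr)2, THF, −78 °C; AcCl, −78 → −40 °C
Reagents that add atoms: acetyl chloride CC(=O)Cl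
Why: Claisen-type C-acylation of the lithium lactone enolate by the acid chloride should occur on the face anti to the tert-butyl group, so that acetyl replaces the lactate hydrogen with retention (self-regeneration of the stereocentre through the acetal carbon) and the future C7 becomes a quaternary, non-enolisable centre (5R in 2, 7R in the target).

Step 2
Reactants: 2 (2S,5R)-5-acetyl-2-tert-butyl-5-methyl-1,3-dioxolan-4-one
Product: 3 (2S,5R)-2-tert-butyl-5-[(2E)-3-(dimethylamino)prop-2-enoyl]-5-methyl-1,3-dioxolan-4-one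
Conditions: Me2NCH(OMe)2 (neat), 90 °C
Reagents that add atoms: N,N-dimethylformamide dimethyl acetal COC(OC)N(C)C
Why: Condensation of the methyl ketone with the amide acetal (enaminone formation) should give the (E)-vinylogous amide, which brings in C1 at the aldehyde oxidation level in a form that is inert to enolates and bases.

Step 3
Reactants: 4 tert-butyl(but-3-yn-1-yloxy)diphenylsilane
Product: 5 tert-butyl[(5-methoxypent-3-yn-1-yl)oxy]diphenylsilane
Conditions: n-BuLi, THF, −78 °C; MeOCH2Cl, −78 → 0 °C
Reagents that add atoms: chloromethyl methyl ether COCCl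
Why: Alkylation of the lithium acetylide with the chloromethyl ether (SN2 alkylation of an alkynyllithium) should give the propargylic methyl ether that holds C3, C4, the methoxy group and the protected side chain.

Step 4
Reactants: 5 tert-butyl[(5-methoxypent-3-yn-1-yl)oxy]diphenylsilane, 6 2-[(tert-butyldimethylsilyl)oxy]-N-methoxy-N-methylacetamide
Product: 8 1-[(tert-butyldimethylsilyl)oxy]-7-[(tert-butyldiphenylsilyl)oxy]-3-methoxyhepta-3,4-dien-2-one, via allenyl ether 7 (not isolated)
Conditions: KOtBu (0.2 equiv), THF, 0 → 23 °C; n-BuLi, −78 °C; then 6, −78 → −40 °C; AcOH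
Reagents that add atoms: none
Why: Base-catalysed propargyl-to-allenyl ether isomerisation, lithiation of the allene at its methoxy-bearing carbon and acylation of this alkoxyallenyllithium by the N-methoxy-N-methylamide (ketone synthesis through a stable tetrahedral chelate) should give the α-methoxy allenyl ketone, in which the allene stores the oxidation level needed at C3.

Step 5
Reactants: 8 1-[(tert-butyldimethylsilyl)oxy]-7-[(tert-butyldiphenylsilyl)oxy]-3-methoxyhepta-3,4-dien-2-one, 3 (2S,5R)-2-tert-butyl-5-[(2E)-3-(dimethylamino)prop-2-enoyl]-5-methyl-1,3-dioxolan-4-one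
Product: 10 (2R)-4-[(tert-butyldimethylsilyl)oxy]-5-{5-[(tert-butyldiphenylsilyl)oxy]-1-methoxypenta-1,2-dien-1-yl}-2-[(2E)-3-(dimethylamino)prop-2-enoyl]-2-methylfuran-3(2H)-one, via hydroxy triketone 9 (not isolated)
Conditions: LiN(SiMe3)2, THF, −78 °C; then 3, −78 → −20 °C; AcOH; then pyridinium p-toluenesulfonate (cat.), 4 Å molecular sieves, CH2Cl2, 0 °C
Reagents that add atoms: none
Why: Claisen acylation of the lithium enolate of 8 (C5 is its only enolisable position) at the activated lactone carbonyl of 3 should expel the acetal oxygen with loss of 2,2-dimethylpropanal, and the freed tertiary hydroxyl should then close onto the C4a ketone and dehydrate under mild acid (α'-hydroxy-1,3-diketone to 3(2H)-furanone cyclodehydration), which ties O7 to C4a without touching the quaternary C7.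

Step 6
Reactants: 10 (2R)-4-[(tert-butyldimethylsilyl)oxy]-5-{5-[(tert-butyldiphenylsilyl)oxy]-1-methoxypenta-1,2-dien-1-yl}-2-[(2E)-3-(dimethylamino)prop-2-enoyl]-2-methylfuran-3(2H)-one
Product: 11 (2R)-5-{5-[(tert-butyldiphenylsilyl)oxy]-1-methoxypenta-1,2-dien-1-yl}-2-[(2E)-3-(dimethylamino)prop-2-enoyl]-2-methyl-3-oxo-2,3-dihydrofuran-4-yl butanoate
Conditions: (PrCO)2O, Bu4NF (1.0 equiv), THF, −78 → −20 °C
Reagents that add atoms: butanoic anhydride CCCC(=O)OC(=O)CCC
Why: Fluoride should cleave the enol silyl ether far faster than the alkyl silyl ether, and the furanone enolate so formed is O-acylated in situ by the anhydride (silyl enol ether to enol ester exchange), which parks the butanoyl group on O5.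

Step 7
Reactants: 11 (2R)-5-{5-[(tert-butyldiphenylsilyl)oxy]-1-methoxypenta-1,2-dien-1-yl}-2-[(2E)-3-(dimethylamino)prop-2-enoyl]-2-methyl-3-oxo-2,3-dihydrofuran-4-yl butanoate
Product: 16 (7R)-3-{3-[(tert-butyldiphenylsilyl)oxy]propyl}-5-hydroxy-4-methoxy-7-methyl-6,8-dioxo-7,8-dihydro-6H-isochromen-7-yl butanoate, via hydroxymethylene ketone 12 (not isolated), via oxygen-bridged adduct 13 (not isolated), via ring-opened enedione 14 (not isolated), via 7-hydroxy 5-butanoate 15 (not isolated)
Conditions: AcOH–H2O–THF (1:1:3), 0 → 23 °C; then NaHCO3 to pH 8, 23 → 40 °C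
Reagents that add atoms: water O
Why: Proposed new method: aqueous acetic acid hydrolyses the vinylogous amide to the hydroxymethylene ketone 12, and at pH 8 its enolate carbon C8a should add to C4a, the oxygen-bearing β-carbon of the furanone enone (6-endo-trig conjugate addition across the five-membered ring), giving the strained 7-oxabicyclo[2.2.1]heptenone 13, whose C4a–O7 bond then breaks by β-elimination with release of strain to give the cyclohexenedione 14. The hydroxymethylene oxygen O2 then closes onto the central allene carbon C3 (6-endo closure, an oxa-6π electrocyclisation of the O2=C1–C8a=C4a–C4=C3 oxatriene tautomer followed by proton shift from C5 to the exocyclic carbon) to give 15, and the free O7 hydroxyl finally takes the butanoyl group from the neighbouring enol ester on O5 through a six-membered tetrahedral intermediate to give 16. The closest known reaction types are the ring-opening and re-closure of chromones, 4-pyranones and 3(2H)-furanones by carbon nucleophiles at the oxygen-bearing carbon, the base-induced opening of the oxygen bridge of 7-oxabicyclo[2.2.1]heptan-2-ones, O-to-O acyl migration in 1,3-diol monoesters and the electrocyclisation of cis-dienals to 2H-pyrans. No stereocentre is created: C7 is quaternary and not enolisable and keeps the configuration set in step 1, while the allene axis and the C8a centre of 13 disappear. The step needs carbon-attack and not oxygen-attack of the ambident enolate, at C4a and not at C3: only the C8a–C4a closure gives a six-membered carbocycle (the alternatives need seven- to nine-membered rings), the furanone holds the C6 carbonyl s-trans to C4a=C5 so that its oxygen cannot reach C3, and the butanoyl group on O5 keeps that oxygen from closing a furan onto C3. At pH 8 the liberated dimethylamine stays protonated and should not cleave the enol ester, and the acyl shift is downhill because an enol ester is exchanged for an alkyl ester and a hydrogen-bonded diosphenol.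

Step 8
Reactants: 16 (7R)-3-{3-[(tert-butyldiphenylsilyl)oxy]propyl}-5-hydroxy-4-methoxy-7-methyl-6,8-dioxo-7,8-dihydro-6H-isochromen-7-yl butanoate
Product: 17 (7R)-5-hydroxy-3-(3-hydroxypropyl)-4-methoxy-7-methyl-6,8-dioxo-7,8-dihydro-6H-isochromen-7-yl butanoate
Conditions: HF·pyridine, pyridine–THF, 0 → 23 °C
Reagents that add atoms: none
Why: Fluoride-mediated cleavage of the silyl ether under mildly acidic buffered conditions (desilylation) should free the primary alcohol without opening the pyran or cleaving the tertiary ester.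

**Compound list**

1 | (2S,5S)-2-tert-butyl-5-methyl-1,3-dioxolan-4-one (cis acetal of (S)-lactic acid and 2,2-dimethylpropanal) | C[C@@H]1O[C@H](C(C)(C)C)OC1=O | starting material
2 | (2S,5R)-5-acetyl-2-tert-butyl-5-methyl-1,3-dioxolan-4-one | C[C@]1(C(C)=O)O[C@H](C(C)(C)C)OC1=O | intermediate
3 | (2S,5R)-2-tert-butyl-5-[(2E)-3-(dimethylamino)prop-2-enoyl]-5-methyl-1,3-dioxolan-4-one | C[C@]1(C(=O)/C=C/N(C)C)O[C@H](C(C)(C)C)OC1=O | intermediate
4 | tert-butyl(but-3-yn-1-yloxy)diphenylsilane | C#CCCO[Si](c1ccccc1)(c1ccccc1)C(C)(C)C | starting material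
5 | tert-butyl[(5-methoxypent-3-yn-1-yl)oxy]diphenylsilane | COCC#CCCO[Si](c1ccccc1)(c1ccccc1)C(C)(C)C | intermediate
6 | 2-[(tert-butyldimethylsilyl)oxy]-N-methoxy-N-methylacetamide | CON(C)C(=O)CO[Si](C)(C)C(C)(C)C | starting material
7 | tert-butyl[(5-methoxypenta-3,4-dien-1-yl)oxy]diphenylsilane (racemic allene) | COC=C=CCCO[Si](c1ccccc1)(c1ccccc1)C(C)(C)C | intermediate
8 | 1-[(tert-butyldimethylsilyl)oxy]-7-[(tert-butyldiphenylsilyl)oxy]-3-methoxyhepta-3,4-dien-2-one (racemic allene) | CC(C)(C)[Si](C)(C)OCC(=O)C(OC)=C=CCCO[Si](c1ccccc1)(c1ccccc1)C(C)(C)C | intermediate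
9 | (1E,4R)-6-[(tert-butyldimethylsilyl)oxy]-12-[(tert-butyldiphenylsilyl)oxy]-1-(dimethylamino)-4-hydroxy-8-methoxy-4-methyldodeca-1,8,9-triene-3,5,7-trione (mixture at C6 and the allene axis) | C[C@@](O)(C(=O)/C=C/N(C)C)C(=O)C(O[Si](C)(C)C(C)(C)C)C(=O)C(OC)=C=CCCO[Si](c1ccccc1)(c1ccccc1)C(C)(C)C | intermediate
10 | (2R)-4-[(tert-butyldimethylsilyl)oxy]-5-{5-[(tert-butyldiphenylsilyl)oxy]-1-methoxypenta-1,2-dien-1-yl}-2-[(2E)-3-(dimethylamino)prop-2-enoyl]-2-methylfuran-3(2H)-one | CC(C)(C)[Si](C)(C)OC1=C(C(OC)=C=CCCO[Si](c2ccccc2)(c2ccccc2)C(C)(C)C)O[C@](C)(C(=O)/C=C/N(C)C)C1=O | intermediate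
11 | (2R)-5-{5-[(tert-butyldiphenylsilyl)oxy]-1-methoxypenta-1,2-dien-1-yl}-2-[(2E)-3-(dimethylamino)prop-2-enoyl]-2-methyl-3-oxo-2,3-dihydrofuran-4-yl butanoate | CCCC(=O)OC1=C(C(OC)=C=CCCO[Si](c2ccccc2)(c2ccccc2)C(C)(C)C)O[C@](C)(C(=O)/C=C/N(C)C)C1=O | intermediate
12 | (2R)-5-{5-[(tert-butyldiphenylsilyl)oxy]-1-methoxypenta-1,2-dien-1-yl}-2-(3-hydroxyprop-2-enoyl)-2-methyl-3-oxo-2,3-dihydrofuran-4-yl butanoate (enol of the 3-oxopropanoyl group) | CCCC(=O)OC1=C(C(OC)=C=CCCO[Si](c2ccccc2)(c2ccccc2)C(C)(C)C)O[C@](C)(C(=O)C=CO)C1=O | intermediate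
13 | 4-{5-[(tert-butyldiphenylsilyl)oxy]-1-methoxypenta-1,2-dien-1-yl}-3-formyl-6-hydroxy-1-methyl-2-oxo-7-oxabicyclo[2.2.1]hept-5-en-5-yl butanoate (bridgeheads are C7 and C4a of the target numbering; C7 as in 11; shown as the C6 enol; mixture at the formyl-bearing carbon) | CCCC(=O)OC1=C(O)[C@]2(C)O[C@@]1(C(OC)=C=CCCO[Si](c3ccccc3)(c3ccccc3)C(C)(C)C)C(C=O)C2=O | intermediate
14 | (5R)-2-{5-[(tert-butyldiphenylsilyl)oxy]-1-methoxypenta-1,2-dien-1-yl}-5-hydroxy-3-(hydroxymethylidene)-5-methyl-4,6-dioxocyclohex-1-en-1-yl butanoate | CCCC(=O)OC1=C(C(OC)=C=CCCO[Si](c2ccccc2)(c2ccccc2)C(C)(C)C)C(=CO)C(=O)[C@@](C)(O)C1=O | intermediate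
15 | (7R)-3-{3-[(tert-butyldiphenylsilyl)oxy]propyl}-7-hydroxy-4-methoxy-7-methyl-6,8-dioxo-7,8-dihydro-6H-isochromen-5-yl butanoate | CCCC(=O)OC1=C2C(OC)=C(CCCO[Si](c3ccccc3)(c3ccccc3)C(C)(C)C)OC=C2C(=O)[C@@](C)(O)C1=O | intermediate
16 | (7R)-3-{3-[(tert-butyldiphenylsilyl)oxy]propyl}-5-hydroxy-4-methoxy-7-methyl-6,8-dioxo-7,8-dihydro-6H-isochromen-7-yl butanoate | CCCC(=O)O[C@]1(C)C(=O)C2=COC(CCCO[Si](c3ccccc3)(c3ccccc3)C(C)(C)C)=C(OC)C2=C(O)C1=O | intermediate
17 | (7R)-5-hydroxy-3-(3-hydroxypropyl)-4-methoxy-7-methyl-6,8-dioxo-7,8-dihydro-6H-isochromen-7-yl butanoate | CCCC(=O)O[C@]1(C)C(=O)C2=COC(CCCO)=C(OC)C2=C(O)C1=O | target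

**Totals and risks**

Total steps: 8. Longest linear sequence: 6 steps (steps 1, 2, 5, 6, 7, 8 from 1; equally steps 3, 4, 5, 6, 7, 8 from 4).

Steps most likely to fail:

Step 7 (proposed new method). The bridged conjugate addition of C8a to C4a may be too slow, so that hydrolysis of the enol ester or oxygen-attack of the ambident enolate takes over; the acyl shift may also lag behind re-closure of O7 onto C1. The fallback uses known chemistry, sets out from 3 and rejoins the route at 17. NaSEt opens the lactone of 3, and the tertiary alkoxide that is set free is capped in the same flask with butanoyl chloride, which should give S-ethyl (2R,4E)-2-(butanoyloxy)-5-(dimethylamino)-2-methyl-3-oxopent-4-enethioate F1. Claisen acylation of the lithium enolate of 8 by this thioester should give the open-chain 2-silyloxy-1,3-diketone F2, in which O7 already carries the butanoate. Aqueous acetic acid followed by piperidinium acetate should then bring about hydrolysis of the vinylogous amide, intramolecular Knoevenagel condensation of C8a with the C4a ketone and oxa-6π electrocyclisation of the resulting oxatriene onto the allene, giving after proton shift the bis-silyl ether F3. HF·pyridine removes both silyl groups and gives 17.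

Step 5. The ring closure may lose chemoselectivity: the freed tertiary hydroxyl can add to the vinylogous amide with loss of dimethylamine, giving an isomeric furanone, in competition with closure onto the C4a ketone. The fallback sets out from 2 and rejoins at 10. The enolate of 8 is acylated by the acetyl lactone 2 in place of 3, so that the arm on C7 offers no second electrophile and acid treatment should give the methyl ketone (2R)-2-acetyl-4-[(tert-butyldimethylsilyl)oxy]-5-{5-[(tert-butyldiphenylsilyl)oxy]-1-methoxypenta-1,2-dien-1-yl}-2-methylfuran-3(2H)-one F4. Me2NCH(OMe)2 then converts the acetyl group of F4 into the vinylogous amide of 10.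

Step 1. Proton transfer from acetyl chloride to the enolate (ketene formation) or O-acylation may outrun C-acylation. The fallback sets out from 1 and rejoins at 2. Aldol addition of the same enolate to acetaldehyde, again anti to tert-butyl, should give the carbinol (2S,5R)-2-tert-butyl-5-(1-hydroxyethyl)-5-methyl-1,3-dioxolan-4-one F5 as a mixture at the carbinol carbon. Oxidation with 1,1,1-triacetoxy-1,1-dihydro-1,2-benziodoxol-3(1H)-one gives 2.

Further compounds
F1 | step 7 | S-ethyl (2R,4E)-2-(butanoyloxy)-5-(dimethylamino)-2-methyl-3-oxopent-4-enethioate | CCCC(=O)O[C@](C)(C(=O)/C=C/N(C)C)C(=O)SCC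
F2 | step 7 | (1E,4R)-6-[(tert-butyldimethylsilyl)oxy]-12-[(tert-butyldiphenylsilyl)oxy]-1-(dimethylamino)-8-methoxy-4-methyl-3,5,7-trioxododeca-1,8,9-trien-4-yl butanoate | CCCC(=O)O[C@](C)(C(=O)/C=C/N(C)C)C(=O)C(O[Si](C)(C)C(C)(C)C)C(=O)C(OC)=C=CCCO[Si](c1ccccc1)(c1ccccc1)C(C)(C)C
F3 | step 7 | (7R)-5-[(tert-butyldimethylsilyl)oxy]-3-{3-[(tert-butyldiphenylsilyl)oxy]propyl}-4-methoxy-7-methyl-6,8-dioxo-7,8-dihydro-6H-isochromen-7-yl butanoate | CCCC(=O)O[C@]1(C)C(=O)C2=COC(CCCO[Si](c3ccccc3)(c3ccccc3)C(C)(C)C)=C(OC)C2=C(O[Si](C)(C)C(C)(C)C)C1=O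
F4 | step 5 | (2R)-2-acetyl-4-[(tert-butyldimethylsilyl)oxy]-5-{5-[(tert-butyldiphenylsilyl)oxy]-1-methoxypenta-1,2-dien-1-yl}-2-methylfuran-3(2H)-one | CC(=O)[C@@]1(C)OC(C(OC)=C=CCCO[Si](c2ccccc2)(c2ccccc2)C(C)(C)C)=C(O[Si](C)(C)C(C)(C)C)C1=O
F5 | step 1 | (2S,5R)-2-tert-butyl-5-(1-hydroxyethyl)-5-methyl-1,3-dioxolan-4-one | C[C@]1(C(C)O)O[C@H](C(C)(C)C)OC1=O
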